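**Plan**

1. The retrosynthesis first cuts the two C6–O ester bonds, giving two units of the bicyclic amino alcohol and (2E,6E)-2,6-dimethylocta-2,6-dienedioic acid (made from geranyl acetate), and then traces the N-methyl group back to a carbamate carbonyl.
2. Numbering is C1, N2, C3, C4, C4a, C5, C6, C7, C7a, with ring A the cyclopentane and ring B the piperidine. In ring B only C3–C4 can be an alkene while both ring-fusion carbons C4a and C7a stay sp3, and C4 carries the methyl group, so this bond is cut to an N-vinyl carbamate on N2 and an isopropenyl group on C4a.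
3. Further cuts are N2–C1 (primary iodide plus tert-butyl N-vinylcarbamate), C4a–C7a of ring A (intramolecular magnesium-ene reaction of an acyclic allylic chloride) and C6–C7 (crotylation of 4-methylpent-3-enal).
4. Forward, the chain is built by crotylation, ring A closes by the magnesium-ene reaction, and ring B closes by ring-closing metathesis with hydrogenation in the same flask. Carbamate reduction, desilylation and double esterification follow.
5. C6 and C7 come from the catalyst-controlled anti-crotylboration, C4a and C7a from the cis-selective ene closure steered by the C7 methyl group, and C4 from hydrogenation on the convex face of the cis-fused enecarbamate. Both E alkenes of the diacid come from geranyl acetate.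

Key step: step 8

Remark: the target SMILES corresponds to the (4S,4aR,6S,7R,7aS) amino alcohol, with H4, H4a and H7a mutually cis and the C6 oxygen cis to the C7 methyl group on the face of ring A opposite to ring B.

**Route**

Step 1
Reactants: 1 4-methylpent-3-en-1-ol
Product: 2 4-methylpent-3-enal
Conditions: Dess–Martin periodinane, NaHCO3, CH2Cl2, 0 °C to rt; filtered through silica, concentrated cold, used at once
Reagents that add atoms: none
Why: Dess–Martin oxidation is mild and buffered, so the β,γ-unsaturated aldehyde should form without migration of the alkene into conjugation, provided the volatile product is kept cold and acid-free.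

Step 2
Reactants: 2 4-methylpent-3-enal; 3 (E)-crotylboronic acid pinacol ester
Product: 5 (3R,4S)-3,7-dimethylocta-1,6-dien-4-ol, via pinacol borate ester 4 (not isolated)
Conditions: (R)-TRIP [(R)-3,3'-bis(2,4,6-triisopropylphenyl)-1,1'-binaphthyl-2,2'-diyl hydrogen phosphate] (5 mol %), 4 Å MS, toluene, −30 °C; aq. NaHCO3 work-up
Reagents that add atoms: none
Why: Chiral phosphoric acid-catalysed crotylboration runs through a closed chair transition state, so the (E)-boronate should give the anti product (the later C6 oxygen and C7 methyl), and the (R)-catalyst is expected to direct addition to the Re face of the aldehyde to give the 4S carbinol; the enantiomeric purity of 5 would be checked through its MTPA esters before continuing.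

Step 3
Reactants: 5 (3R,4S)-3,7-dimethylocta-1,6-dien-4-ol
Product: 6 tert-butyl{[(3R,4S)-3,7-dimethylocta-1,6-dien-4-yl]oxy}dimethylsilane
Conditions: TBSCl, imidazole, DMF, rt
Reagents that add atoms: tert-butyldimethylsilyl chloride, CC(C)(C)[Si](C)(C)Cl
Why: Standard silylation of a secondary alcohol; the silyl ether masks the hydroxyl through the organomagnesium, metathesis and hydride steps.

Step 4
Reactants: 6 tert-butyl{[(3R,4S)-3,7-dimethylocta-1,6-dien-4-yl]oxy}dimethylsilane
Product: 7 (2E,5S,6R)-5-[(tert-butyldimethylsilyl)oxy]-2,6-dimethylocta-2,7-dien-1-ol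
Conditions: SeO2 (cat.), t-BuOOH, salicylic acid (cat.), CH2Cl2, rt
Reagents that add atoms: tert-butyl hydroperoxide, CC(C)(C)OO (oxygen source, relayed by selenium dioxide, O=[Se]=O)
Why: Catalytic SeO2 allylic oxidation (ene reaction then [2,3]-sigmatropic shift) attacks the electron-rich trisubstituted alkene at its (E)-methyl group and should give the (E)-allylic alcohol, the monosubstituted vinyl group being much less reactive.

Step 5
Reactants: 7 (2E,5S,6R)-5-[(tert-butyldimethylsilyl)oxy]-2,6-dimethylocta-2,7-dien-1-ol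
Product: 8 tert-butyl{[(3R,4S,6E)-8-chloro-3,7-dimethylocta-1,6-dien-4-yl]oxy}dimethylsilane
Conditions: MsCl, 2,4,6-collidine, LiCl, DMF, 0 °C
Reagents that add atoms: lithium chloride, [Li+].[Cl-] (chloride source; methanesulfonyl chloride, CS(=O)(=O)Cl, feeds the same chloride pool)
Why: Mesylation and in situ SN2 displacement by chloride converts a primary allylic alcohol into the allylic chloride without allylic transposition or loss of the E geometry.

Step 6
Reactants: 8 tert-butyl{[(3R,4S,6E)-8-chloro-3,7-dimethylocta-1,6-dien-4-yl]oxy}dimethylsilane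
Product: 11 tert-butyl{[(1S,2R,3S,4S)-3-(iodomethyl)-2-methyl-4-(prop-1-en-2-yl)cyclopentyl]oxy}dimethylsilane, via allylic Grignard reagent 9 (not isolated), via cyclopentylmethyl Grignard reagent 10 (not isolated)
Conditions: Mg powder (activated, excess), Et2O, slow addition at −60 °C; then 60 °C (sealed vessel); then I2, THF, −78 to 0 °C
Reagents that add atoms: iodine, II
Why: In the intramolecular magnesium-ene reaction the 2-alkenylmagnesium chloride adds through its substituted terminus to the vinyl group in a six-centre transition state with transfer of magnesium, which closes ring A with the isopropenyl group (C4a) and the CH2Mg group (C7a) cis; the C7 methyl group is expected to sit equatorial in the folded transition state, the smaller silyloxy group at C6 then being axial, so that the CH2Mg group ends trans to the methyl, and iodinolysis of the C–Mg bond gives the iodide.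

Step 7
Reactants: 11 tert-butyl{[(1S,2R,3S,4S)-3-(iodomethyl)-2-methyl-4-(prop-1-en-2-yl)cyclopentyl]oxy}dimethylsilane; 12 tert-butyl N-ethenylcarbamate
Product: 13 tert-butyl N-ethenyl-N-{[(1S,2R,3S,5S)-3-[(tert-butyldimethylsilyl)oxy]-2-methyl-5-(prop-1-en-2-yl)cyclopentyl]methyl}carbamate
Conditions: NaH, DMF, 0 to 50 °C
Reagents that add atoms: none
Why: N-alkylation of the sodium salt of a secondary carbamate by a primary iodide (SN2) is standard, N-vinyl carbamates are alkylated on nitrogen under these conditions, and no stereocentre is touched.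

Step 8
Reactants: 13 tert-butyl N-ethenyl-N-{[(1S,2R,3S,5S)-3-[(tert-butyldimethylsilyl)oxy]-2-methyl-5-(prop-1-en-2-yl)cyclopentyl]methyl}carbamate
Product: 15 tert-butyl (4S,4aR,6S,7R,7aS)-6-[(tert-butyldimethylsilyl)oxy]-4,7-dimethyloctahydro-2H-cyclopenta[c]pyridine-2-carboxylate, via cyclic enecarbamate 14 (not isolated)
Conditions: second-generation Grubbs catalyst RuCl2(=CHPh)(H2IMes)(PCy3) (10 mol %), toluene (5 mM), 80 °C, argon sparge; then EtOH, Pd/C, H2 (3 bar), rt, same flask
Reagents that add atoms: none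
Why: The ruthenium benzylidene exchanges onto the N-vinyl group, the new alkylidene engages the 1,1-disubstituted isopropenyl alkene by [2+2] cycloaddition and cycloreversion, and ethene is expelled, so that the C3–C4 bond forms. The closest known reaction type is enamide–olefin ring-closing metathesis of N-acyl-N-vinyl amines to five- and six-membered cyclic enecarbamates with this catalyst, followed by heterogeneous hydrogenation in the same vessel. Ring B closes as a six-membered ring with both alkene carbons ending inside it, the two reacting groups being held on adjacent cis positions of ring A. The only new stereocentre, C4, is set in the hydrogenation: the cis-fused enecarbamate is cup-shaped, ring A shields the concave face, and hydrogen on Pd/C should add syn from the convex face that carries H4a and H7a, which gives H4 cis to H4a (4S). The step needs metathesis between exactly two alkenes without alkene migration or dimerisation; the substrate has no third alkene, the carbamate keeps the nitrogen from binding ruthenium, and high dilution with removal of ethene favours closure. The silyl ether and the tert-butyl carbamate are inert to both catalysts.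

Step 9
Reactants: 15 tert-butyl (4S,4aR,6S,7R,7aS)-6-[(tert-butyldimethylsilyl)oxy]-4,7-dimethyloctahydro-2H-cyclopenta[c]pyridine-2-carboxylate
Product: 16 (4S,4aR,6S,7R,7aS)-6-[(tert-butyldimethylsilyl)oxy]-2,4,7-trimethyloctahydro-1H-cyclopenta[c]pyridine
Conditions: LiAlH4, THF, reflux; H2O/aq. NaOH work-up
Reagents that add atoms: none
Why: Hydride reduction of a carbamate with LiAlH4 expels tert-butoxide and takes the carbonyl carbon down to the N-methyl group; the stereocentres are untouched, and any silyl ether lost here would converge on the product of step 10.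

Step 10
Reactants: 16 (4S,4aR,6S,7R,7aS)-6-[(tert-butyldimethylsilyl)oxy]-2,4,7-trimethyloctahydro-1H-cyclopenta[c]pyridine
Product: 17 (4S,4aR,6S,7R,7aS)-2,4,7-trimethyloctahydro-1H-cyclopenta[c]pyridin-6-ol
Conditions: HCl (1.25 M in MeOH), rt; then aq. NaOH
Reagents that add atoms: none
Why: Acid-catalysed methanolysis of the secondary silyl ether, with the amine held as its hydrochloride and freed on basification; the C6–O bond is not broken, so the configuration is kept.

Step 11
Reactants: 18 geranyl acetate [(2E)-3,7-dimethylocta-2,6-dien-1-yl acetate]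
Product: 19 (2E,6E)-8-hydroxy-3,7-dimethylocta-2,6-dien-1-yl acetate
Conditions: SeO2 (cat.), t-BuOOH, salicylic acid (cat.), CH2Cl2, rt
Reagents that add atoms: tert-butyl hydroperoxide, CC(C)(C)OO (oxygen source, relayed by selenium dioxide, O=[Se]=O)
Why: The same SeO2 allylic oxidation should hydroxylate the (E)-methyl group of the distal trisubstituted alkene, the allylic acetate deactivating the proximal one.

Step 12
Reactants: 19 (2E,6E)-8-hydroxy-3,7-dimethylocta-2,6-dien-1-yl acetate
Product: 20 (2E,6E)-2,6-dimethylocta-2,6-diene-1,8-diol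
Conditions: K2CO3 (cat.), MeOH, rt
Reagents that add atoms: none
Why: Base-catalysed transesterification with methanol removes the acetate without touching the alkenes.

Step 13
Reactants: 20 (2E,6E)-2,6-dimethylocta-2,6-diene-1,8-diol
Product: 21 (2E,6E)-2,6-dimethylocta-2,6-dienedial
Conditions: MnO2 (activated, excess), CH2Cl2, rt
Reagents that add atoms: none
Why: MnO2 oxidation is selective for allylic alcohols and should convert both termini into enals with the E geometry kept at room temperature.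

Step 14
Reactants: 21 (2E,6E)-2,6-dimethylocta-2,6-dienedial
Product: 22 (2E,6E)-2,6-dimethylocta-2,6-dienedioic acid
Conditions: NaClO2, NaH2PO4, 2-methylbut-2-ene, t-BuOH/H2O, rt
Reagents that add atoms: sodium chlorite, [Na+].[O-]Cl=O
Why: Pinnick oxidation converts enals into conjugated acids without isomerising or chlorinating the alkenes, the added alkene scavenging the hypochlorous acid formed.

Step 15
Reactants: 17 (4S,4aR,6S,7R,7aS)-2,4,7-trimethyloctahydro-1H-cyclopenta[c]pyridin-6-ol (2.2 equiv); 22 (2E,6E)-2,6-dimethylocta-2,6-dienedioic acid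
Product: 23 bis[(4S,4aR,6S,7R,7aS)-2,4,7-trimethyloctahydro-1H-cyclopenta[c]pyridin-6-yl] (2E,6E)-2,6-dimethylocta-2,6-dienedioate
Conditions: DCC, DMAP, CH2Cl2, 0 °C to rt
Reagents that add atoms: none
Why: Steglich esterification acylates both C6 hydroxyls with retention because the alcohol C–O bond is not broken, and conjugated acids of this type should not deconjugate under carbodiimide/DMAP activation; since two homochiral units are joined, a minor enantiomer of 17 would end up mainly in a separable diastereomeric diester.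

**Compound list**

1 | 4-methylpent-3-en-1-ol | CC(C)=CCCO | starting material
2 | 4-methylpent-3-enal | CC(C)=CCC=O | intermediate
3 | (E)-crotylboronic acid pinacol ester | C/C=C/CB1OC(C)(C)C(C)(C)O1 | starting material
4 | 2-{[(3R,4S)-3,7-dimethylocta-1,6-dien-4-yl]oxy}-4,4,5,5-tetramethyl-1,3,2-dioxaborolane (not isolated) | CC(C)=CC[C@H](OB1OC(C)(C)C(C)(C)O1)[C@H](C)C=C | intermediate
5 | (3R,4S)-3,7-dimethylocta-1,6-dien-4-ol | CC(C)=CC[C@H](O)[C@H](C)C=C | intermediate
6 | tert-butyl{[(3R,4S)-3,7-dimethylocta-1,6-dien-4-yl]oxy}dimethylsilane | CC(C)=CC[C@H](O[Si](C)(C)C(C)(C)C)[C@H](C)C=C | intermediate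
7 | (2E,5S,6R)-5-[(tert-butyldimethylsilyl)oxy]-2,6-dimethylocta-2,7-dien-1-ol | OC/C(C)=C/C[C@H](O[Si](C)(C)C(C)(C)C)[C@H](C)C=C | intermediate
8 | tert-butyl{[(3R,4S,6E)-8-chloro-3,7-dimethylocta-1,6-dien-4-yl]oxy}dimethylsilane | ClC/C(C)=C/C[C@H](O[Si](C)(C)C(C)(C)C)[C@H](C)C=C | intermediate
9 | [(2E,5S,6R)-5-[(tert-butyldimethylsilyl)oxy]-2,6-dimethylocta-2,7-dien-1-yl]magnesium chloride (not isolated) | Cl[Mg]C/C(C)=C/C[C@H](O[Si](C)(C)C(C)(C)C)[C@H](C)C=C | intermediate
10 | {[(1S,2R,3S,5S)-3-[(tert-butyldimethylsilyl)oxy]-2-methyl-5-(prop-1-en-2-yl)cyclopentyl]methyl}magnesium chloride (not isolated) | CC(C)(C)[Si](C)(C)O[C@H]1C[C@H](C(C)=C)[C@H](C[Mg]Cl)[C@H]1C | intermediate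
11 | tert-butyl{[(1S,2R,3S,4S)-3-(iodomethyl)-2-methyl-4-(prop-1-en-2-yl)cyclopentyl]oxy}dimethylsilane | CC(C)(C)[Si](C)(C)O[C@H]1C[C@H](C(C)=C)[C@H](CI)[C@H]1C | intermediate
12 | tert-butyl N-ethenylcarbamate | C=CNC(=O)OC(C)(C)C | starting material
13 | tert-butyl N-ethenyl-N-{[(1S,2R,3S,5S)-3-[(tert-butyldimethylsilyl)oxy]-2-methyl-5-(prop-1-en-2-yl)cyclopentyl]methyl}carbamate | CC(C)(C)[Si](C)(C)O[C@H]1C[C@H](C(C)=C)[C@H](CN(C=C)C(=O)OC(C)(C)C)[C@H]1C | intermediate
14 | tert-butyl (4aS,6S,7R,7aS)-6-[(tert-butyldimethylsilyl)oxy]-4,7-dimethyl-1,4a,5,6,7,7a-hexahydro-2H-cyclopenta[c]pyridine-2-carboxylate (not isolated) | CC(C)(C)[Si](C)(C)O[C@H]1C[C@H]2[C@H](CN(C(=O)OC(C)(C)C)C=C2C)[C@H]1C | intermediate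
15 | tert-butyl (4S,4aR,6S,7R,7aS)-6-[(tert-butyldimethylsilyl)oxy]-4,7-dimethyloctahydro-2H-cyclopenta[c]pyridine-2-carboxylate | CC(C)(C)[Si](C)(C)O[C@H]1C[C@H]2[C@H](CN(C(=O)OC(C)(C)C)C[C@H]2C)[C@H]1C | intermediate
16 | (4S,4aR,6S,7R,7aS)-6-[(tert-butyldimethylsilyl)oxy]-2,4,7-trimethyloctahydro-1H-cyclopenta[c]pyridine | CC(C)(C)[Si](C)(C)O[C@H]1C[C@H]2[C@H](CN(C)C[C@H]2C)[C@H]1C | intermediate
17 | (4S,4aR,6S,7R,7aS)-2,4,7-trimethyloctahydro-1H-cyclopenta[c]pyridin-6-ol | O[C@H]1C[C@H]2[C@H](CN(C)C[C@H]2C)[C@H]1C | intermediate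
18 | geranyl acetate | CC(C)=CCC/C(C)=C/COC(C)=O | starting material
19 | (2E,6E)-8-hydroxy-3,7-dimethylocta-2,6-dien-1-yl acetate | OC/C(C)=C/CC/C(C)=C/COC(C)=O | intermediate
20 | (2E,6E)-2,6-dimethylocta-2,6-diene-1,8-diol | OC/C(C)=C/CC/C(C)=C/CO | intermediate
21 | (2E,6E)-2,6-dimethylocta-2,6-dienedial | O=C/C(C)=C/CC/C(C)=C/C=O | intermediate
22 | (2E,6E)-2,6-dimethylocta-2,6-dienedioic acid | OC(=O)/C(C)=C/CC/C(C)=C/C(O)=O | intermediate
23 | bis[(4S,4aR,6S,7R,7aS)-2,4,7-trimethyloctahydro-1H-cyclopenta[c]pyridin-6-yl] (2E,6E)-2,6-dimethylocta-2,6-dienedioate | C/C(=C\C(=O)O[C@H]1C[C@H]2[C@H](CN(C)C[C@H]2C)[C@H]1C)CC/C=C(\C)C(=O)O[C@H]1C[C@H]2[C@H](CN(C)C[C@H]2C)[C@H]1C | target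

**Step count and risks**

Total step count: 15. Longest linear sequence: 11 steps (steps 1 to 10, then step 15); the diacid branch is steps 11 to 14.

Steps most likely to fail:

Step 8. The metathesis may stall, because the ruthenium alkylidene formed at the N-vinyl group can be held by the carbamate oxygen and the 1,1-disubstituted partner engages slowly. Ruthenium hydride formed on catalyst decay may also move the isopropenyl double bond towards C4a. The fallback closes ring B at N2–C3 by condensation and keeps the same hydrogenation for C4. It sets out from 13. Hydrolysis of the N-vinyl group with aqueous oxalic acid in THF would give tert-butyl N-{[(1S,2R,3S,5S)-3-[(tert-butyldimethylsilyl)oxy]-2-methyl-5-(prop-1-en-2-yl)cyclopentyl]methyl}carbamate F1. Hydroboration of the isopropenyl group with 9-BBN and oxidation (NaOH, H2O2) would give tert-butyl N-{[3-[(tert-butyldimethylsilyl)oxy]-5-(1-hydroxypropan-2-yl)-2-methylcyclopentyl]methyl}carbamate F2, with the ring centres unchanged and both side-chain epimers usable. Dess–Martin oxidation would give tert-butyl N-{[3-[(tert-butyldimethylsilyl)oxy]-2-methyl-5-(1-oxopropan-2-yl)cyclopentyl]methyl}carbamate F3. Cyclodehydration of its N-Boc hemiaminal (PPTS, toluene, 80 °C) would give the enecarbamate 14, where the route is rejoined; 14 would then be hydrogenated over Pd/C to 15 as in step 8.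

Step 6. Magnesium insertion may be accompanied by Wurtz-type homocoupling of the allylic chloride. More seriously, facial control in the ene closure may be poor, because the transition state that keeps the C7 methyl group equatorial forces the C6 silyloxy group axial. The fallback runs the sequence in the C6-epimeric series, where both groups are equatorial, and corrects C6 in the last step by an esterification with inversion. It sets out from aldehyde 2.
- Crotylboration with (Z)-crotylboronic acid pinacol ester and (S)-TRIP would give, through 2-{[(3R,4R)-3,7-dimethylocta-1,6-dien-4-yl]oxy}-4,4,5,5-tetramethyl-1,3,2-dioxaborolane F4, the syn alcohol (3R,4R)-3,7-dimethylocta-1,6-dien-4-ol F5.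
- Silylation as in step 3 would give tert-butyl{[(3R,4R)-3,7-dimethylocta-1,6-dien-4-yl]oxy}dimethylsilane F6.
- SeO2 oxidation as in step 4 would give (2E,5R,6R)-5-[(tert-butyldimethylsilyl)oxy]-2,6-dimethylocta-2,7-dien-1-ol F7.
- Chlorination as in step 5 would give tert-butyl{[(3R,4R,6E)-8-chloro-3,7-dimethylocta-1,6-dien-4-yl]oxy}dimethylsilane F8.
- Magnesium insertion would give [(2E,5R,6R)-5-[(tert-butyldimethylsilyl)oxy]-2,6-dimethylocta-2,7-dien-1-yl]magnesium chloride F9, which should cyclise to {[(1S,2R,3R,5S)-3-[(tert-butyldimethylsilyl)oxy]-2-methyl-5-(prop-1-en-2-yl)cyclopentyl]methyl}magnesium chloride F10.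
- Iodinolysis would give tert-butyl{[(1R,2R,3S,4S)-3-(iodomethyl)-2-methyl-4-(prop-1-en-2-yl)cyclopentyl]oxy}dimethylsilane F11.
- Alkylation of 12 as in step 7 would give tert-butyl N-ethenyl-N-{[(1S,2R,3R,5S)-3-[(tert-butyldimethylsilyl)oxy]-2-methyl-5-(prop-1-en-2-yl)cyclopentyl]methyl}carbamate F12.
- Metathesis as in step 8 would give tert-butyl (4aS,6R,7R,7aS)-6-[(tert-butyldimethylsilyl)oxy]-4,7-dimethyl-1,4a,5,6,7,7a-hexahydro-2H-cyclopenta[c]pyridine-2-carboxylate F13, and hydrogenation in the same flask tert-butyl (4S,4aR,6R,7R,7aS)-6-[(tert-butyldimethylsilyl)oxy]-4,7-dimethyloctahydro-2H-cyclopenta[c]pyridine-2-carboxylate F14.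
- LiAlH4 would give (4S,4aR,6R,7R,7aS)-6-[(tert-butyldimethylsilyl)oxy]-2,4,7-trimethyloctahydro-1H-cyclopenta[c]pyridine F15, and HCl in MeOH would give (4S,4aR,6R,7R,7aS)-2,4,7-trimethyloctahydro-1H-cyclopenta[c]pyridin-6-ol F16.
- A double Mitsunobu esterification of F16 with diacid 22 (PPh3, DIAD, THF) should invert both C6 centres and give 23, where the route is rejoined.

Step 7. The SN2 displacement at the β-branched primary iodide may be slow, so that E2 elimination to the exocyclic alkene or C-alkylation of the ambident vinylcarbamate anion competes. The fallback introduces nitrogen with a small nucleophile and builds the N-vinyl carbamate by acylation of an imine. It sets out from 11. NaN3 in DMF would give tert-butyl{[(1S,2R,3S,4S)-3-(azidomethyl)-2-methyl-4-(prop-1-en-2-yl)cyclopentyl]oxy}dimethylsilane F17. Staudinger reduction (PPh3, THF/H2O) would give [(1S,2R,3S,5S)-3-[(tert-butyldimethylsilyl)oxy]-2-methyl-5-(prop-1-en-2-yl)cyclopentyl]methanamine F18. Condensation with acetaldehyde (MgSO4, CH2Cl2, 0 °C) would give N-{[(1S,2R,3S,5S)-3-[(tert-butyldimethylsilyl)oxy]-2-methyl-5-(prop-1-en-2-yl)cyclopentyl]methyl}ethanimine F19. Acylation with methyl chloroformate and Et3N would give methyl N-ethenyl-N-{[(1S,2R,3S,5S)-3-[(tert-butyldimethylsilyl)oxy]-2-methyl-5-(prop-1-en-2-yl)cyclopentyl]methyl}carbamate F20. Metathesis as in step 8 would give methyl (4aS,6S,7R,7aS)-6-[(tert-butyldimethylsilyl)oxy]-4,7-dimethyl-1,4a,5,6,7,7a-hexahydro-2H-cyclopenta[c]pyridine-2-carboxylate F21, and hydrogenation in the same flask methyl (4S,4aR,6S,7R,7aS)-6-[(tert-butyldimethylsilyl)oxy]-4,7-dimethyloctahydro-2H-cyclopenta[c]pyridine-2-carboxylate F22. LiAlH4 would reduce F22 to 16, where the route is rejoined.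

Further compounds

F1 | step 8 | tert-butyl N-{[(1S,2R,3S,5S)-3-[(tert-butyldimethylsilyl)oxy]-2-methyl-5-(prop-1-en-2-yl)cyclopentyl]methyl}carbamate | CC(C)(C)[Si](C)(C)O[C@H]1C[C@H](C(C)=C)[C@H](CNC(=O)OC(C)(C)C)[C@H]1C
F2 | step 8 | tert-butyl N-{[3-[(tert-butyldimethylsilyl)oxy]-5-(1-hydroxypropan-2-yl)-2-methylcyclopentyl]methyl}carbamate (ring centres as in 13, side-chain epimers) | CC(C)(C)[Si](C)(C)O[C@H]1C[C@H](C(C)CO)[C@H](CNC(=O)OC(C)(C)C)[C@H]1C
F3 | step 8 | tert-butyl N-{[3-[(tert-butyldimethylsilyl)oxy]-2-methyl-5-(1-oxopropan-2-yl)cyclopentyl]methyl}carbamate (ring centres as in 13, side-chain epimers) | CC(C)(C)[Si](C)(C)O[C@H]1C[C@H](C(C)C=O)[C@H](CNC(=O)OC(C)(C)C)[C@H]1C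
F4 | step 6 | 2-{[(3R,4R)-3,7-dimethylocta-1,6-dien-4-yl]oxy}-4,4,5,5-tetramethyl-1,3,2-dioxaborolane | CC(C)=CC[C@@H](OB1OC(C)(C)C(C)(C)O1)[C@H](C)C=C
F5 | step 6 | (3R,4R)-3,7-dimethylocta-1,6-dien-4-ol | CC(C)=CC[C@@H](O)[C@H](C)C=C
F6 | step 6 | tert-butyl{[(3R,4R)-3,7-dimethylocta-1,6-dien-4-yl]oxy}dimethylsilane | CC(C)=CC[C@@H](O[Si](C)(C)C(C)(C)C)[C@H](C)C=C
F7 | step 6 | (2E,5R,6R)-5-[(tert-butyldimethylsilyl)oxy]-2,6-dimethylocta-2,7-dien-1-ol | OC/C(C)=C/C[C@@H](O[Si](C)(C)C(C)(C)C)[C@H](C)C=C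
F8 | step 6 | tert-butyl{[(3R,4R,6E)-8-chloro-3,7-dimethylocta-1,6-dien-4-yl]oxy}dimethylsilane | ClC/C(C)=C/C[C@@H](O[Si](C)(C)C(C)(C)C)[C@H](C)C=C
F9 | step 6 | [(2E,5R,6R)-5-[(tert-butyldimethylsilyl)oxy]-2,6-dimethylocta-2,7-dien-1-yl]magnesium chloride | Cl[Mg]C/C(C)=C/C[C@@H](O[Si](C)(C)C(C)(C)C)[C@H](C)C=C
F10 | step 6 | {[(1S,2R,3R,5S)-3-[(tert-butyldimethylsilyl)oxy]-2-methyl-5-(prop-1-en-2-yl)cyclopentyl]methyl}magnesium chloride | CC(C)(C)[Si](C)(C)O[C@@H]1C[C@H](C(C)=C)[C@H](C[Mg]Cl)[C@H]1C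
F11 | step 6 | tert-butyl{[(1R,2R,3S,4S)-3-(iodomethyl)-2-methyl-4-(prop-1-en-2-yl)cyclopentyl]oxy}dimethylsilane | CC(C)(C)[Si](C)(C)O[C@@H]1C[C@H](C(C)=C)[C@H](CI)[C@H]1C
F12 | step 6 | tert-butyl N-ethenyl-N-{[(1S,2R,3R,5S)-3-[(tert-butyldimethylsilyl)oxy]-2-methyl-5-(prop-1-en-2-yl)cyclopentyl]methyl}carbamate | CC(C)(C)[Si](C)(C)O[C@@H]1C[C@H](C(C)=C)[C@H](CN(C=C)C(=O)OC(C)(C)C)[C@H]1C
F13 | step 6 | tert-butyl (4aS,6R,7R,7aS)-6-[(tert-butyldimethylsilyl)oxy]-4,7-dimethyl-1,4a,5,6,7,7a-hexahydro-2H-cyclopenta[c]pyridine-2-carboxylate | CC(C)(C)[Si](C)(C)O[C@@H]1C[C@H]2[C@H](CN(C(=O)OC(C)(C)C)C=C2C)[C@H]1C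
F14 | step 6 | tert-butyl (4S,4aR,6R,7R,7aS)-6-[(tert-butyldimethylsilyl)oxy]-4,7-dimethyloctahydro-2H-cyclopenta[c]pyridine-2-carboxylate | CC(C)(C)[Si](C)(C)O[C@@H]1C[C@H]2[C@H](CN(C(=O)OC(C)(C)C)C[C@H]2C)[C@H]1C
F15 | step 6 | (4S,4aR,6R,7R,7aS)-6-[(tert-butyldimethylsilyl)oxy]-2,4,7-trimethyloctahydro-1H-cyclopenta[c]pyridine | CC(C)(C)[Si](C)(C)O[C@@H]1C[C@H]2[C@H](CN(C)C[C@H]2C)[C@H]1C
F16 | step 6 | (4S,4aR,6R,7R,7aS)-2,4,7-trimethyloctahydro-1H-cyclopenta[c]pyridin-6-ol | O[C@@H]1C[C@H]2[C@H](CN(C)C[C@H]2C)[C@H]1C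
F17 | step 7 | tert-butyl{[(1S,2R,3S,4S)-3-(azidomethyl)-2-methyl-4-(prop-1-en-2-yl)cyclopentyl]oxy}dimethylsilane | CC(C)(C)[Si](C)(C)O[C@H]1C[C@H](C(C)=C)[C@H](CN=[N+]=[N-])[C@H]1C
F18 | step 7 | [(1S,2R,3S,5S)-3-[(tert-butyldimethylsilyl)oxy]-2-methyl-5-(prop-1-en-2-yl)cyclopentyl]methanamine | CC(C)(C)[Si](C)(C)O[C@H]1C[C@H](C(C)=C)[C@H](CN)[C@H]1C
F19 | step 7 | N-{[(1S,2R,3S,5S)-3-[(tert-butyldimethylsilyl)oxy]-2-methyl-5-(prop-1-en-2-yl)cyclopentyl]methyl}ethanimine (imine geometry not fixed) | CC(C)(C)[Si](C)(C)O[C@H]1C[C@H](C(C)=C)[C@H](CN=CC)[C@H]1C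
F20 | step 7 | methyl N-ethenyl-N-{[(1S,2R,3S,5S)-3-[(tert-butyldimethylsilyl)oxy]-2-methyl-5-(prop-1-en-2-yl)cyclopentyl]methyl}carbamate | CC(C)(C)[Si](C)(C)O[C@H]1C[C@H](C(C)=C)[C@H](CN(C=C)C(=O)OC)[C@H]1C
F21 | step 7 | methyl (4aS,6S,7R,7aS)-6-[(tert-butyldimethylsilyl)oxy]-4,7-dimethyl-1,4a,5,6,7,7a-hexahydro-2H-cyclopenta[c]pyridine-2-carboxylate | CC(C)(C)[Si](C)(C)O[C@H]1C[C@H]2[C@H](CN(C(=O)OC)C=C2C)[C@H]1C
F22 | step 7 | methyl (4S,4aR,6S,7R,7aS)-6-[(tert-butyldimethylsilyl)oxy]-4,7-dimethyloctahydro-2H-cyclopenta[c]pyridine-2-carboxylate | CC(C)(C)[Si](C)(C)O[C@H]1C[C@H]2[C@H](CN(C(=O)OC)C[C@H]2C)[C@H]1C
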